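Count the catalyst's half-lives.

| flask | starting material | reagent | capture agent | free catalyst | remark |
|---|---|---|---|---|---|
| grey | 0.53 M | 0.318 M | 0.037 M | 0.53 mM | run made earlier |
| ochre | 0.53 M | 0.318 M | 0.058 M | 0.53 mM | run made earlier |
| flask | 0.53 M | 0.318 M | 0.0265 M | 0.53 mM |  |

| run | time / min | target / % | starting material / % |
|---|---|---|---|
| grey | 0.500 | 2.5 | 97.4 |
| grey | 0.833 | 3.4 | 96.5 |
| grey | 1.33 | 5.4 | 94.3 |
| grey | 2.00 | 7.7 | 92.3 |
| grey | 3.00 | 9.6 | 90.0 |
| grey | 4.00 | 11.7 | 88.2 |
| grey | 6.00 | 14.8 | 85.1 |
| ochre | 0.500 | 2.4 | 97.5 |
| ochre | 0.833 | 2.8 | 96.5 |
| ochre | 1.33 | 5.2 | 94.9 |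
| ochre | 2.00 | 7.0 | 93.8 |
| ochre | 3.00 | 8.2 | 91.6 |
| ochre | 4.00 | 9.7 | 90.0 |
| ochre | 6.00 | 11.1 | 89.3 |

(scatter of a reading: 0.3 percentage points)

- no earlier run changes the charge of reagent; that part of a forecast is a guess

- apparent order in reagent when 20 % of the starting material are converted (percent change of the rate of making target for one percent more reagent charged)

- In the grey and ochre runs the first readings give nearly the same rate of making target, on average 0.0490 /min as a fraction of the charge, but the rate then falls, and falls faster in the ochre run, which holds more capture agent.
- A bench rule treats this as a catalyst dying at a steady pace, so that the rate halves in each half-life. Between the window up to 2.00 min and the window from 4.00 min to 6.00 min, whose centres lie 4.00 min apart, the readings give a half-life of 3.05 min in the grey run and a shorter 1.72 min in the ochre run.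
- Half-life times capture agent charged comes to 0.113 M·min and 0.0999 M·min, both readings with their scatter, so with the other charges held as in these runs the half-life is taken as inverse to the capture agent, and the mean 0.106 M·min divided by the flask's charge gives an estimate of the rate half-life in the flask, 4.01 min.
- The same rule estimates the final target in the flask as early rate times half-life over ln(2), which is 28.4 %.
- The rule holds the reagent constant, and that is its border: if one reagent goes per target, the mark of 20 % conversion takes a third of the reagent charged in the flask, so this reckoning gives no order in reagent, and no run varies the reagent.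
- The forecast puts the order at 0.9, with a range from 0.1 to 1.7, and says “its order is a guess from the mechanism”.
- The flask gives 0.57, lower than the forecast and inside its range.

    catalyst intermediate D + capture agent → trapped intermediate (k = 0.390 /M/s)
    reagent + free catalyst → catalyst intermediate A (k = 16.0 /M/s)
    catalyst intermediate A → by-product + catalyst intermediate B (k = 4.70 /s)
    catalyst intermediate B → catalyst intermediate C (k = 5.50 /s)
    catalyst intermediate E ⇌ free catalyst + target (K = 1.60 M, k = 9.40 /s)
    2 reagent → self-condensation product (k = 0.00220 /M/s)
    starting material + catalyst intermediate C → catalyst intermediate D (k = 10.0 /M/s)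
    catalyst intermediate D ⇌ catalyst intermediate E (K = 0.780, k = 4.70 /s)

- The flask reaches the mark at 8.71 min, which is 2.17 of the reckoned half-lives of 4.01 min, and the trapped intermediate, an off-cycle form, holds 48.3 % of the catalyst at 4.00 min, about half, and 71.7 % at 8.00 min.  At 2.56 min in the flask, catalyst intermediate D goes on to catalyst intermediate E at 460 times the rate at which it meets the capture agent, the forward step alone counted, and still at 80.0 min the flask holds target at 25.9 %, with >99.9 % of the catalyst trapped.

Readings and results are calculated for substances that don't exist; the scatter is artificial.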